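**Strategy.** The flavone is cut at three bonds of ring C: C4a–C4, C4–C3 and O1–C2. The C4 carbonyl carbon, which sits alone between C4a of the phloroglucinol-type ring A and C3, is supplied as carbon monoxide, while C2–C3 with ring B comes from an aryl acetylene. Because ring A carries oxygen at C5, C7 and C8a in a symmetric 1,3,5-pattern, a peracetylated 2-iodophloroglucinol with two equivalent ortho acetates can serve as the aryl partner. One palladium-catalysed carbonylative alkynylation followed by amine-triggered ring closure builds the whole pyranone in a single operation. Mild methanolysis of the remaining acetates then delivers the target.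

Key step: step 6

Remark on the chemistry: diethylamine in step 6 may also remove some of the C5 or C7 acetate; such material is carried on together with 12, because step 7 converts all of it into 13.

**Step 1**
Reactants: 1 phloroglucinol (benzene-1,3,5-triol)
Product: 2 2-iodobenzene-1,3,5-triol (2-iodophloroglucinol)
Conditions: I2 (1.0 equiv, added slowly), NaHCO3 (1.1 equiv), THF/H2O (1:1), 0 °C to rt; crude product used at once
Reagents that add atoms: iodine, II
Why: Electrophilic aromatic iodination of a strongly activated phenol under bicarbonate buffering; the three ring CH positions are equivalent, and one equivalent of iodine added slowly at 0 °C should hold the reaction at the mono-iodide, which is acetylated immediately because it is sensitive to air and light.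

**Step 2**
Reactants: 2 2-iodobenzene-1,3,5-triol
Product: 3 2-iodobenzene-1,3,5-triyl triacetate
Conditions: Ac2O (4 equiv), DMAP (cat.), pyridine, 0 °C to rt
Reagents that add atoms: acetic anhydride, CC(=O)OC(C)=O
Why: Nucleophile-catalysed O-acetylation of phenols is fast even for the two hydroxyls flanking iodine and should turn the labile iodotriol into a bench-stable, less electron-rich aryl iodide suited to oxidative addition.

**Step 3**
Reactants: 4 1,2,3,4-tetramethoxybenzene
Product: 5 1-iodo-2,3,4,5-tetramethoxybenzene
Conditions: NIS (1.05 equiv), CF3CO2H (cat.), MeCN, rt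
Reagents that add atoms: N-iodosuccinimide, O=C1CCC(=O)N1I
Why: Electrophilic aromatic iodination with acid-activated N-iodosuccinimide suits polymethoxyarenes, and since C5 and C6 of 4 are symmetry-equivalent (each ortho to one methoxy group and para to another) only one mono-iodide can form.

**Step 4**
Reactants: 5 1-iodo-2,3,4,5-tetramethoxybenzene; 6 trimethylsilylacetylene
Product: 7 trimethyl[(2,3,4,5-tetramethoxyphenyl)ethynyl]silane
Conditions: PdCl2(PPh3)2 (3 mol%), CuI (5 mol%), Et3N/THF (1:1, degassed), 50 °C
Reagents that add atoms: none
Why: Sonogashira coupling of an aryl iodide with a silyl-capped terminal alkyne; the C–I bond should undergo oxidative addition despite the electron-rich ring and the ortho methoxy group, and the silyl cap prevents double arylation.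

**Step 5**
Reactants: 7 trimethyl[(2,3,4,5-tetramethoxyphenyl)ethynyl]silane
Product: 8 1-ethynyl-2,3,4,5-tetramethoxybenzene
Conditions: K2CO3 (0.2 equiv), MeOH, rt
Reagents that add atoms: none
Why: Methoxide-mediated protodesilylation of an alkynylsilane is selective and leaves the aryl methyl ethers untouched; the terminal alkyne is used promptly to limit oxidative dimerisation.

**Step 6**
Reactants: 3 2-iodobenzene-1,3,5-triyl triacetate; 8 1-ethynyl-2,3,4,5-tetramethoxybenzene; 9 carbon monoxide
Product: 12 5,7-diacetoxy-2-(2,3,4,5-tetramethoxyphenyl)-4H-chromen-4-one, via ynone 10 (not isolated), via enaminone phenol 11 (not isolated)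
Conditions: PdCl2(PPh3)2 (5 mol%), Ph2P(CH2)3PPh2 (5 mol%), thiourea (5 mol%), CO (balloon, 1 atm), Et2NH (degassed), 40 °C
Reagents that add atoms: none
Why: Zerovalent palladium, formed in situ from PdCl2(PPh3)2, inserts into the C–I bond of 3, CO insertion gives an aroyl complex of divalent palladium, and amine-assisted transfer of the acetylide of 8 followed by reductive elimination forms C4a–C4 and C4–C3 in ynone 10. Diethylamine then adds to the ynone and cleaves one ortho acetate to give enaminone phenol 11, whose phenoxide attacks C2 and expels diethylamine, forming O1–C2. The closest known reaction type is the palladium-catalysed carbonylative Sonogashira coupling–annulation of o-iodophenol acetates with terminal alkynes to flavones. Ring C closes in the 6-endo mode by addition–elimination at the β-carbon of the enaminone, which is why 5-exo closure to an aurone is not expected; no stereocentre is created. The step needs CO uptake to outrun direct alkynylation and needs the loss of one acetate to be unambiguous: copper-free conditions under CO favour insertion at the hindered, electron-rich aryl palladium bond, and the mirror plane through the C–I bond and the para C–O bond of 3 makes the two ortho acetates equivalent, so either one leads to the same O1. Further loss of the C5 or C7 acetate is harmless because step 7 removes both.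

**Step 7**
Reactants: 12 5,7-diacetoxy-2-(2,3,4,5-tetramethoxyphenyl)-4H-chromen-4-one
Product: 13 5,7-dihydroxy-2-(2,3,4,5-tetramethoxyphenyl)-4H-chromen-4-one (5,7-dihydroxy-2',3',4',5'-tetramethoxyflavone)
Conditions: K2CO3 (2.5 equiv), MeOH, rt; then 1 M HCl to pH 3
Reagents that add atoms: none
Why: Base-mediated transesterification (methanolysis) of aryl acetates proceeds at room temperature, where the γ-pyrone ring and the four aryl methyl ethers are inert, and it also converges any partly deacetylated material from step 6 on the same product.

**Compound list**

1 | phloroglucinol (benzene-1,3,5-triol) | Oc1cc(O)cc(O)c1 | starting material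
2 | 2-iodobenzene-1,3,5-triol | Oc1cc(O)c(I)c(O)c1 | intermediate
3 | 2-iodobenzene-1,3,5-triyl triacetate | CC(=O)Oc1cc(OC(C)=O)c(I)c(OC(C)=O)c1 | intermediate
4 | 1,2,3,4-tetramethoxybenzene | COc1ccc(OC)c(OC)c1OC | starting material
5 | 1-iodo-2,3,4,5-tetramethoxybenzene | COc1cc(I)c(OC)c(OC)c1OC | intermediate
6 | trimethylsilylacetylene | C#C[Si](C)(C)C | starting material
7 | trimethyl[(2,3,4,5-tetramethoxyphenyl)ethynyl]silane | COc1cc(C#C[Si](C)(C)C)c(OC)c(OC)c1OC | intermediate
8 | 1-ethynyl-2,3,4,5-tetramethoxybenzene | C#Cc1cc(OC)c(OC)c(OC)c1OC | intermediate
9 | carbon monoxide | [C-]#[O+] | starting material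
10 | 2-[3-(2,3,4,5-tetramethoxyphenyl)prop-2-ynoyl]benzene-1,3,5-triyl triacetate (ynone) | CC(=O)Oc1cc(OC(C)=O)c(C(=O)C#Cc2cc(OC)c(OC)c(OC)c2OC)c(OC(C)=O)c1 | intermediate
11 | (E)-3-(diethylamino)-1-(2,4-diacetoxy-6-hydroxyphenyl)-3-(2,3,4,5-tetramethoxyphenyl)prop-2-en-1-one (enaminone phenol; alkene geometry assumed E and lost on ring closure) | O=C(c1c(O)cc(OC(C)=O)cc1OC(C)=O)/C=C(\c1cc(OC)c(OC)c(OC)c1OC)N(CC)CC | intermediate
12 | 5,7-diacetoxy-2-(2,3,4,5-tetramethoxyphenyl)-4H-chromen-4-one | COc1cc(-c2cc(=O)c3c(OC(C)=O)cc(OC(C)=O)cc3o2)c(OC)c(OC)c1OC | intermediate
13 | 5,7-dihydroxy-2-(2,3,4,5-tetramethoxyphenyl)-4H-chromen-4-one | COc1cc(-c2cc(=O)c3c(O)cc(O)cc3o2)c(OC)c(OC)c1OC | target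

**Step count**

Total steps: 7. Longest linear sequence: 5 steps (4 → 5 → 7 → 8 → 12 → 13); the ring A branch (1 → 2 → 3) joins at step 6.

**Steps most likely to fail**

1. Step 6. The acetates may be aminolysed before oxidative addition, leaving an electron-rich iodophenoxide that inserts palladium slowly. The aroyl palladium species may be intercepted by diethylamine to give an amide, or alkynylation may occur without CO uptake. The fallback takes C4 from a preformed carboxyl carbon instead of CO and sets out from alkyne 8. Commercial 2,4,6-trihydroxybenzoic acid is peracetylated (Ac2O, cat. H2SO4, rt) to 2,4,6-triacetoxybenzoic acid F1. Oxalyl chloride with catalytic DMF in CH2Cl2 converts it into 2,4,6-triacetoxybenzoyl chloride F2. An acyl Sonogashira coupling of F2 with 8 (PdCl2(PPh3)2, CuI, Et3N, THF, rt) should give ynone 10, now isolated. Diethylamine in THF at rt to 40 °C then effects the same conjugate addition, acetate aminolysis and 6-endo closure through 11, and the route is rejoined at 12.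

2. Step 1. Over-iodination and oxidative decomposition of the very electron-rich triol may erode the mono-iodide during reaction or isolation. The fallback replaces electrophilic substitution by directed ortho-metalation and sets out from 1. Chloromethyl methyl ether with iPr2NEt in CH2Cl2 gives 1,3,5-tris(methoxymethoxy)benzene F3. n-BuLi in THF at 0 °C removes the proton between two acetal oxygens to give [2,4,6-tris(methoxymethoxy)phenyl]lithium F4, which is not isolated. Quenching with I2 at −78 °C gives 2-iodo-1,3,5-tris(methoxymethoxy)benzene F5, a stable, purifiable mono-iodide. Catalytic HCl in MeOH at rt cleaves the three acetals, and the route is rejoined at 2, which is concentrated and acetylated directly as in step 2.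

3. Step 4. Oxidative addition into the electron-rich, ortho-substituted C–I bond may be sluggish, so that copper-mediated dimerisation of the alkyne takes over. The fallback builds the alkyne by one-carbon homologation of an aldehyde and sets out from 4. Rieche formylation (Cl2CHOMe, TiCl4, CH2Cl2, 0 °C, aqueous quench) should give 2,3,4,5-tetramethoxybenzaldehyde F6, the two free ring positions being equivalent. Dimethyl (1-diazo-2-oxopropyl)phosphonate (Bestmann–Ohira reagent) with K2CO3 in MeOH at rt converts F6 into the terminal alkyne, and the route is rejoined at 8, bypassing 5 and 7.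

**Further compounds**

F1 | step 6 | 2,4,6-triacetoxybenzoic acid | CC(=O)Oc1cc(OC(C)=O)c(C(=O)O)c(OC(C)=O)c1
F2 | step 6 | 2,4,6-triacetoxybenzoyl chloride | CC(=O)Oc1cc(OC(C)=O)c(C(=O)Cl)c(OC(C)=O)c1
F3 | step 1 | 1,3,5-tris(methoxymethoxy)benzene | COCOc1cc(OCOC)cc(OCOC)c1
F4 | step 1 | [2,4,6-tris(methoxymethoxy)phenyl]lithium | [Li]c1c(OCOC)cc(OCOC)cc1OCOC
F5 | step 1 | 2-iodo-1,3,5-tris(methoxymethoxy)benzene | COCOc1cc(OCOC)c(I)c(OCOC)c1
F6 | step 4 | 2,3,4,5-tetramethoxybenzaldehyde | COc1cc(C=O)c(OC)c(OC)c1OC
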